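**Retrosynthetic overview**
1. Target 8 ⇐ 7 by hydride cleavage of two N‑acyl oxazolidinones (gives the C3/C4 CH2OH groups) and desilylation of the phenols.
2. 7 ⇐ two molecules of aldehyde 4 + fumaroyl bis‑imide 6 in one reductive radical–polar [3+2] annulation; this step forms the only ring (the oxolane). C2–C3 forms by addition of an α‑alkoxybenzyl radical to the fumarate, C4–C5 by enolate/oxocarbenium closure, and the ring O is one aldehyde oxygen.
3. Stereocontrol: C3/C4 from the two auxiliaries of 6, which shield the same alkene face; C2/C5 from ring closure plus Lewis‑acid equilibration to the all‑trans isomer.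
4. 4 ⇐ syringaldehyde 3 ⇐ 3,5‑dibromo‑4‑hydroxybenzaldehyde 2 ⇐ p‑cresol 1.
5. 6 ⇐ fumaryl chloride 5 + (R)‑4‑benzyl‑2‑oxazolidinone.

Assumption: the SMILES is read as the all‑trans (2S,3R,4R,5S) isomer; the oxazolidinone is a recoverable chiral auxiliary reagent that leaves no atoms in the target.

**Step 1**
Reactants: 1 p‑cresol
Product: 2 3,5‑dibromo‑4‑hydroxybenzaldehyde
Conditions: Br2 (4.2 equiv), o‑dichlorobenzene, 35 °C then 150–160 °C; then H2O, 100 °C
Reagents that add atoms: bromine, BrBr; water, O
Why: Electrophilic aromatic dibromination ortho to the phenol, then thermal benzylic gem‑dibromination and hydrolysis of the benzal bromide (the known one‑pot bromination–hydrolysis of p‑cresol); no stereocenter.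

**Step 2**
Reactants: 2 3,5‑dibromo‑4‑hydroxybenzaldehyde
Product: 3 syringaldehyde (4‑hydroxy‑3,5‑dimethoxybenzaldehyde)
Conditions: NaOMe (4 equiv), CuCl (10 mol %), DMF/MeOH, 115 °C; H3O+ workup
Reagents that add atoms: sodium methoxide, C[O-].[Na+]
Why: Copper(I)‑catalysed Ullmann‑type methoxylation of both aryl bromides, assisted by the ortho phenoxide, with the aldehyde untouched (known syringaldehyde process).

**Step 3**
Reactants: 3 syringaldehyde
Product: 4 4‑[(tert‑butyldimethylsilyl)oxy]‑3,5‑dimethoxybenzaldehyde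
Conditions: TBSCl, imidazole, DMF, rt
Reagents that add atoms: tert‑butyldimethylsilyl chloride, CC(C)(C)[Si](C)(C)Cl
Why: Standard silyl ether protection masks the acidic phenol against TMSI, Ti(III) and hydride while keeping the ring electron‑rich.

**Step 4**
Reactants: 5 fumaryl chloride
Product: 6 (4R,4'R)‑3,3'‑[(E)‑but‑2‑enedioyl]bis(4‑benzyl‑1,3‑oxazolidin‑2‑one)
Conditions: (R)‑4‑benzyl‑2‑oxazolidinone (2.05 equiv), n‑BuLi, THF, −78 °C; then 5, −78 → 0 °C
Reagents that add atoms: (R)‑4‑benzyl‑2‑oxazolidinone, O=C1N[C@H](Cc2ccccc2)CO1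
Why: Double N‑acylation of the lithiated Evans oxazolidinone gives the C2‑symmetric fumaroyl bis‑imide, in which both benzyl groups shield the same alkene face once each imide is chelated.

**Step 5 (key step)**
Reactants: 4 4‑[(tert‑butyldimethylsilyl)oxy]‑3,5‑dimethoxybenzaldehyde (2.2 equiv); 6 fumaroyl bis‑imide (1.0 equiv)
Product: 7 (4R,4'R)‑3,3'‑{[(2S,3S,4S,5S)‑2,5‑bis(4‑TBSO‑3,5‑dimethoxyphenyl)oxolane‑3,4‑diyl]dicarbonyl}bis(4‑benzyl‑1,3‑oxazolidin‑2‑one); all‑trans ring
Conditions: 4, TMSI (2.3 equiv), CH2Cl2, −78 → −40 °C; add 6·MgI2 (2.2 equiv); Cp2TiCl (2.5 equiv, THF) added slowly, −78 °C; then −20 °C, 2 h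
Reagents that add atoms: none (one aldehyde oxygen leaves as (Me3Si)2O)
Why: Proposed new method: TMSI converts 4 in situ into its α‑iodo silyl ether / bis(α‑iodobenzyl) ether, Ti(III) abstracts iodine to give an α‑alkoxybenzyl radical that adds (Giese) to the MgI2‑chelated fumaroyl bis‑imide on the face anti to both benzyl groups (C3 = S), a second Ti(III) reduces the α‑acyl radical to the chelated Z‑enolate, which closes on the remaining oxocarbenium arm from the same face (C4 = S, 3,4‑trans), and the aryl groups end trans to their neighbours through the ring‑closure transition state and TMSI/MgI2‑mediated reversible ionisation of the benzylic C–O bonds (all‑trans is the thermodynamic isomer); the closest known reaction types are the samarium‑mediated [3+2] of alkenes with carbonyl‑ylide equivalents from aldehyde‑derived α‑iodoalkyl silyl ethers, Lewis‑acid‑controlled radical conjugate additions to oxazolidinone fumarates, and Ti(III) radical additions to acrylates that end as titanium enolates.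

**Step 6**
Reactants: 7 oxolane bis‑imide
Product: 8 huazhongilexin, [(2S,3R,4R,5S)‑2,5‑bis(4‑hydroxy‑3,5‑dimethoxyphenyl)oxolane‑3,4‑diyl]dimethanol
Conditions: LiBH4 (4 equiv), MeOH (4 equiv), THF, 0 °C; then TBAF (2.5 equiv), 0 °C → rt, same flask; NH4Cl workup
Reagents that add atoms: none
Why: Standard reductive cleavage of the N‑acyl oxazolidinones to primary alcohols (auxiliary recovered) followed by fluoride desilylation of the aryl silyl ethers; no stereocenter is touched (the C3/C4 descriptors change from S to R only because CH2OH ranks below C2/C5).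

**Compound list**
1 | p‑cresol (4‑methylphenol) | Cc1ccc(O)cc1 | starting material
2 | 3,5‑dibromo‑4‑hydroxybenzaldehyde | O=Cc1cc(Br)c(O)c(Br)c1 | intermediate
3 | syringaldehyde | COc1cc(C=O)cc(OC)c1O | intermediate
4 | 4‑[(tert‑butyldimethylsilyl)oxy]‑3,5‑dimethoxybenzaldehyde | COc1cc(C=O)cc(OC)c1O[Si](C)(C)C(C)(C)C | intermediate
5 | fumaryl chloride | O=C(Cl)/C=C/C(=O)Cl | starting material
6 | (4R,4'R)‑3,3'‑[(E)‑but‑2‑enedioyl]bis(4‑benzyl‑1,3‑oxazolidin‑2‑one) | O=C(/C=C/C(=O)N1[C@H](Cc2ccccc2)COC1=O)N1[C@H](Cc2ccccc2)COC1=O | intermediate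
7 | (2S,3S,4S,5S)‑2,5‑bis(4‑TBSO‑3,5‑dimethoxyphenyl)oxolane‑3,4‑dicarbonyl bis[(R)‑4‑benzyl‑2‑oxazolidinone] imide | COc1cc([C@H]2O[C@H](c3cc(OC)c(O[Si](C)(C)C(C)(C)C)c(OC)c3)[C@@H](C(=O)N4[C@H](Cc5ccccc5)COC4=O)[C@@H]2C(=O)N6[C@H](Cc7ccccc7)COC6=O)cc(OC)c1O[Si](C)(C)C(C)(C)C | intermediate
8 | huazhongilexin, (2S,3R,4R,5S) | COc1cc([C@H]2O[C@H](c3cc(OC)c(O)c(OC)c3)[C@@H](CO)[C@@H]2CO)cc(OC)c1O | target
F1 | 3,3'‑[(E)‑but‑2‑enedioyl]bis(4‑benzyl‑1,3‑oxazolidin‑2‑one) (C2‑symmetric; made by the method of step 4 from 5 and the appropriate oxazolidinone enantiomer; auxiliary drawn without its configuration here and in F2) | O=C(/C=C/C(=O)N1C(Cc2ccccc2)COC1=O)N1C(Cc2ccccc2)COC1=O | intermediate (fallback)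
F2 | (2S,3S,4S,5S)‑2,5‑bis(4‑TBSO‑3,5‑dimethoxyphenyl)oxolane‑3,4‑dicarbonyl bis(4‑benzyl‑2‑oxazolidinone) imide (from F1) | COc1cc([C@H]2O[C@H](c3cc(OC)c(O[Si](C)(C)C(C)(C)C)c(OC)c3)[C@@H](C(=O)N4C(Cc5ccccc5)COC4=O)[C@@H]2C(=O)N6C(Cc7ccccc7)COC6=O)cc(OC)c1O[Si](C)(C)C(C)(C)C | intermediate (fallback)

**Totals**
Total steps: 6. Longest linear sequence: 5 (1 → 2 → 3 → 4 → 7 → 8); step 4 is a one‑step side branch.

**Steps most likely to fail, with fallbacks**
1. Step 5. The risks are competing benzylic radical dimerisation or Friedel–Crafts alkylation, poor face selectivity, and incomplete C2/C5 equilibration. Fallback: convert 4 to the (E)‑stilbene (McMurry) and its trans‑epoxide, then use photoinduced electron transfer (acridinium sensitiser) to open the oxirane radical cation and capture it with bis‑imide F1 (the enantiomer that gives the (3S,4S) adduct F2, used in place of 7) in a [3+2]; correct any residual C2/C5 epimers by photocatalytic reversible hydrogen‑atom transfer (quinuclidine/thiol).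
2. Step 6. The risks are endocyclic oxazolidinone opening or β‑alkoxy elimination at the hindered, β‑oxygenated acyl groups. Fallback: hydrolyse the auxiliaries with LiOOH to the diacid, reduce with BH3·SMe2 under non‑basic conditions, then TBAF.
3. Step 4. The risk is oligomerisation or conjugate addition of the lithiated auxiliary to fumaryl chloride or to 6. Fallback: open maleic anhydride with the lithiated auxiliary, isomerise Z → E (catalytic iodine or thiyl radical), activate the free acid as the pivaloyl mixed anhydride and add the second auxiliary.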